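**Plan**

1. Retrosynthetically the four silyl ethers come off last. Then the ring oxygen O1, which sits between the arene carbon C8a and the vinylic C2–H of the 4-pyranone, is excised, so ring C becomes the enone of a 2-aryl-inden-1-one (pyranone = indenone + one oxygen atom).
2. The indenone is cut at C2–aryl (isoflavone C3–C1′, Pd ketone α-arylation with a preformed bromochromene) and at the A-ring C6–CH2 bond (B-alkyl Suzuki–Miyaura). The indanone comes from a symmetric 3-arylpropanoic acid by Friedel–Crafts acylation, so the alkyl group lies between the two oxygens without any regiochemical choice.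
3. Forward order: indanone (ring A plus the carbocycle) → side chain → chromene ring B attached → dehydrogenation → oxygen-insertion ring expansion to the pyranone → desilylation.
4. Stereochemistry: the target has no stereocentre, axis or stereogenic double bond, so nothing has to be set. The stereocentres of intermediates 15, 17, 18 and 20 are racemic and are destroyed again.

Key step: step 13

Remark: the target is achiral, so "single enantiomer" simply means the compound as drawn; compounds 1, 8 and 12 and all reagents are taken to be commercially available.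

**Route**

Step 1
Reactants: 1 4-bromo-3,5-dimethoxybenzaldehyde
Product: 4 3-(4-bromo-3,5-dimethoxyphenyl)propanoic acid, via arylidene Meldrum's acid 2 (not isolated), via benzyl Meldrum's acid 3 (not isolated)
Conditions: Meldrum's acid, HCO2H/Et3N (5:2), 95 °C; aq. HCl work-up
Reagents that add atoms: Meldrum's acid, CC1(C)OC(=O)CC(=O)O1
Why: One-pot reductive Knoevenagel homologation, in which the aldehyde condenses with Meldrum's acid, formate transfers hydride to the arylidene and the benzyl Meldrum's acid loses acetone and CO2 on heating; no metal is present, so the aryl bromide should survive.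

Step 2
Reactants: 4 3-(4-bromo-3,5-dimethoxyphenyl)propanoic acid
Product: 5 6-bromo-5,7-dimethoxy-2,3-dihydro-1H-inden-1-one
Conditions: Eaton's reagent (P2O5/MeSO3H), 60 °C
Reagents that add atoms: none
Why: Intramolecular Friedel–Crafts acylation at one of two symmetry-equivalent positions that are ortho and para to the methoxy groups, so only one indanone can form.

Step 3
Reactants: 5 6-bromo-5,7-dimethoxy-2,3-dihydro-1H-inden-1-one
Product: 6 6-bromo-5,7-dihydroxy-2,3-dihydro-1H-inden-1-one
Conditions: BBr3, CH2Cl2, −78 °C → rt; H2O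
Reagents that add atoms: none
Why: Lewis-acid cleavage of aryl methyl ethers (BBr3 demethylation), carried out before any acid-sensitive group is in the molecule.

Step 4
Reactants: 6 6-bromo-5,7-dihydroxy-2,3-dihydro-1H-inden-1-one
Product: 7 6-bromo-5,7-bis(triisopropylsilyloxy)-2,3-dihydro-1H-inden-1-one
Conditions: TIPSOTf, 2,6-lutidine, CH2Cl2, 0 °C
Reagents that add atoms: triisopropylsilyl triflate, CC(C)[Si](OS(=O)(=O)C(F)(F)F)(C(C)C)C(C)C
Why: Silyl-triflate silylation of hindered phenols; TIPS is chosen because it should survive the basic couplings and the acidic peroxide step and later screens the C1 carbonyl.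

Step 5
Reactants: 8 2-methylbut-3-en-2-ol
Product: 9 tert-butyldimethyl[(2-methylbut-3-en-2-yl)oxy]silane
Conditions: TBSOTf, 2,6-lutidine, CH2Cl2, 0 °C → rt
Reagents that add atoms: tert-butyldimethylsilyl triflate, CC(C)(C)[Si](C)(C)OS(=O)(=O)C(F)(F)F
Why: Silyl-triflate silylation of a tertiary alcohol; the ether keeps the hydroxyl out of the hydroboration and later prevents ionisation or cyclisation of the tertiary centre.

Step 6
Reactants: 7 6-bromo-5,7-bis(triisopropylsilyloxy)-2,3-dihydro-1H-inden-1-one; 9 tert-butyldimethyl[(2-methylbut-3-en-2-yl)oxy]silane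
Product: 11 6-[3-(tert-butyldimethylsilyloxy)-3-methylbutyl]-5,7-bis(triisopropylsilyloxy)-2,3-dihydro-1H-inden-1-one, via B-alkyl-9-BBN 10 (not isolated)
Conditions: 9 (slight excess), 9-BBN, THF, rt; then 7, Pd(OAc)2/SPhos, aq. K3PO4, THF, 65 °C
Reagents that add atoms: none
Why: Anti-Markovnikov hydroboration of the terminal alkene followed by B-alkyl Suzuki–Miyaura coupling, with a bulky biaryl phosphine to drive oxidative addition and reductive elimination at the di-ortho-substituted bromide; the ketone and silyl ethers should tolerate aqueous phosphate.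

Step 7
Reactants: 12 7-hydroxy-2,2-dimethylchroman-4-one
Product: 13 6-bromo-7-hydroxy-2,2-dimethylchroman-4-one
Conditions: NBS (1.0 equiv), MeCN, 0 °C
Reagents that add atoms: N-bromosuccinimide, O=C1CCC(=O)N1Br
Why: Electrophilic aromatic bromination at C6, which is ortho to the phenol, para to the ring ether oxygen and less hindered than C8, in line with the 5-bromination of 2,4-dioxygenated acetophenones.

Step 8
Reactants: 13 6-bromo-7-hydroxy-2,2-dimethylchroman-4-one
Product: 14 6-bromo-2,2-dimethyl-7-(triisopropylsilyloxy)chroman-4-one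
Conditions: TIPSCl, imidazole, DMF, rt
Reagents that add atoms: triisopropylsilyl chloride, CC(C)[Si](Cl)(C(C)C)C(C)C
Why: Imidazole-promoted silylation of a phenol, a standard protection.

Step 9
Reactants: 14 6-bromo-2,2-dimethyl-7-(triisopropylsilyloxy)chroman-4-one
Product: 15 6-bromo-2,2-dimethyl-7-(triisopropylsilyloxy)chroman-4-ol (racemic)
Conditions: NaBH4, EtOH/THF, 0 °C
Reagents that add atoms: none
Why: Borohydride reduction of the aryl ketone; the new stereocentre is racemic and is removed in the next step.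

Step 10
Reactants: 15 6-bromo-2,2-dimethyl-7-(triisopropylsilyloxy)chroman-4-ol
Product: 16 6-bromo-2,2-dimethyl-7-(triisopropylsilyloxy)-2H-chromene
Conditions: TsOH·H2O (cat.), toluene, 80 °C
Reagents that add atoms: none
Why: Acid-catalysed E1 dehydration through the oxygen-stabilised benzylic cation, the usual entry to 2,2-dimethyl-2H-chromenes.

Step 11
Reactants: 11 6-[3-(tert-butyldimethylsilyloxy)-3-methylbutyl]-5,7-bis(triisopropylsilyloxy)-2,3-dihydro-1H-inden-1-one; 16 6-bromo-2,2-dimethyl-7-(triisopropylsilyloxy)-2H-chromene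
Product: 17 6-[3-(tert-butyldimethylsilyloxy)-3-methylbutyl]-2-[2,2-dimethyl-7-(triisopropylsilyloxy)-2H-chromen-6-yl]-5,7-bis(triisopropylsilyloxy)-2,3-dihydro-1H-inden-1-one (racemic)
Conditions: Pd2(dba)3, t-Bu3P·HBF4, NaOt-Bu, toluene, 70 °C
Reagents that add atoms: none
Why: Palladium-catalysed α-arylation of a ketone enolate (Buchwald–Hartwig type); mono-arylation is expected because the product rests as its hindered, more stabilised enolate, and the OTIPS group next to the carbonyl should suppress self-aldol.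

Step 12
Reactants: 17 6-[3-(tert-butyldimethylsilyloxy)-3-methylbutyl]-2-[2,2-dimethyl-7-(triisopropylsilyloxy)-2H-chromen-6-yl]-5,7-bis(triisopropylsilyloxy)-2,3-dihydro-1H-inden-1-one
Product: 19 6-[3-(tert-butyldimethylsilyloxy)-3-methylbutyl]-2-[2,2-dimethyl-7-(triisopropylsilyloxy)-2H-chromen-6-yl]-5,7-bis(triisopropylsilyloxy)-1H-inden-1-one, via α-phenylselanyl ketone 18 (not isolated)
Conditions: LiHMDS, THF, −78 °C; PhSeCl; then NaIO4, NaHCO3, THF/MeOH/H2O, rt
Reagents that add atoms: none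
Why: Enolate α-selenation followed by selenoxide syn-elimination; the only β-hydrogens are on C3, so the double bond can only form inside the five-membered ring, and periodate should leave the chromene alkene alone.

Step 13
Reactants: 19 6-[3-(tert-butyldimethylsilyloxy)-3-methylbutyl]-2-[2,2-dimethyl-7-(triisopropylsilyloxy)-2H-chromen-6-yl]-5,7-bis(triisopropylsilyloxy)-1H-inden-1-one
Product: 21 6-[3-(tert-butyldimethylsilyloxy)-3-methylbutyl]-3-[2,2-dimethyl-7-(triisopropylsilyloxy)-2H-chromen-6-yl]-5,7-bis(triisopropylsilyloxy)-4H-chromen-4-one, via C3 hydroperoxide 20 (not isolated)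
Conditions: urea·H2O2 (4 equiv), TsOH·H2O (0.2 equiv), CH2Cl2/HFIP 4:1, 0 °C → rt
Reagents that add atoms: hydrogen peroxide (supplied as its urea adduct), OO
Why: Proposed new method: under acidic, hydrogen-bond-donating conditions (no base, which would give the Weitz–Scheffer epoxide) hydrogen peroxide should add in conjugate fashion to C3 of the indenone to give the benzylic hydroperoxide 20; protonation of its terminal oxygen then triggers a Hock-type 1,2-shift of the arene carbon C3a from C3 to oxygen with loss of water, and the cyclic oxocarbenium ion loses the acidic proton on the aryl- and acyl-bearing carbon to give the 4-pyranone. The closest known reaction type is the acid-catalysed Hock rearrangement of cyclic benzylic hydroperoxides (1-indanyl hydroperoxide ring-expands to the 2-chromanol stage), combined with acid-catalysed hydroperoxidation of an enone. The pyranone is not closed by a cyclisation but arises by ring expansion of the five-membered ring (the C3a–C3 bond is exchanged for C3a–O and O–C3), so no ring-closure mode applies. No stereocentre is created, and the two stereocentres of 20 vanish on rearrangement and elimination. Two selectivities are needed: peroxide must attack C3 and not the carbonyl carbon (which would open a Baeyer–Villiger path to a 3-arylcoumarin), which the OTIPS group at C7 and the ortho-silyloxyaryl group at C2 should secure by screening C1 while C3 is an unhindered CH; and the arene carbon must migrate in preference to hydride or C2, which follows the usual Hock order and is helped by the para alkyl group. The chromone product should be inert to H2O2/acid and accumulate, and because every hydroxyl is silylated neither quinone formation nor chroman formation from the tertiary centre should interfere.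

Step 14
Reactants: 21 6-[3-(tert-butyldimethylsilyloxy)-3-methylbutyl]-3-[2,2-dimethyl-7-(triisopropylsilyloxy)-2H-chromen-6-yl]-5,7-bis(triisopropylsilyloxy)-4H-chromen-4-one
Product: 22 5,7-dihydroxy-3-(7-hydroxy-2,2-dimethyl-2H-chromen-6-yl)-6-(3-hydroxy-3-methylbutyl)-4H-chromen-4-one (CNP0113306.0)
Conditions: TBAF (8 equiv), THF, 0 °C → 45 °C; AcOH quench
Reagents that add atoms: none
Why: Fluoride-mediated desilylation, in which the aryl TIPS ethers should cleave at room temperature and the tertiary TBS ether on warming, with no acid present that could cyclise the tertiary alcohol onto a neighbouring phenol or hydrate the chromene.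

**Compound list**

1 | 4-bromo-3,5-dimethoxybenzaldehyde | COc1cc(C=O)cc(OC)c1Br | starting material
2 | 5-[(4-bromo-3,5-dimethoxyphenyl)methylidene]-2,2-dimethyl-1,3-dioxane-4,6-dione (in-flask species) | COc1cc(C=C2C(=O)OC(C)(C)OC2=O)cc(OC)c1Br | intermediate
3 | 5-[(4-bromo-3,5-dimethoxyphenyl)methyl]-2,2-dimethyl-1,3-dioxane-4,6-dione (in-flask species) | COc1cc(CC2C(=O)OC(C)(C)OC2=O)cc(OC)c1Br | intermediate
4 | 3-(4-bromo-3,5-dimethoxyphenyl)propanoic acid | COc1cc(CCC(=O)O)cc(OC)c1Br | intermediate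
5 | 6-bromo-5,7-dimethoxy-2,3-dihydro-1H-inden-1-one | COc1cc2CCC(=O)c2c(OC)c1Br | intermediate
6 | 6-bromo-5,7-dihydroxy-2,3-dihydro-1H-inden-1-one | Oc1cc2CCC(=O)c2c(O)c1Br | intermediate
7 | 6-bromo-5,7-bis(triisopropylsilyloxy)-2,3-dihydro-1H-inden-1-one | CC(C)[Si](Oc1cc2CCC(=O)c2c(O[Si](C(C)C)(C(C)C)C(C)C)c1Br)(C(C)C)C(C)C | intermediate
8 | 2-methylbut-3-en-2-ol | CC(C)(O)C=C | starting material
9 | tert-butyldimethyl[(2-methylbut-3-en-2-yl)oxy]silane | CC(C)(C=C)O[Si](C)(C)C(C)(C)C | intermediate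
10 | 9-[3-(tert-butyldimethylsilyloxy)-3-methylbutyl]-9-borabicyclo[3.3.1]nonane (in-flask species) | CC(C)(CCB1C2CCCC1CCC2)O[Si](C)(C)C(C)(C)C | intermediate
11 | 6-[3-(tert-butyldimethylsilyloxy)-3-methylbutyl]-5,7-bis(triisopropylsilyloxy)-2,3-dihydro-1H-inden-1-one | CC(C)(O[Si](C)(C)C(C)(C)C)CCc1c(O[Si](C(C)C)(C(C)C)C(C)C)cc2CCC(=O)c2c1O[Si](C(C)C)(C(C)C)C(C)C | intermediate
12 | 7-hydroxy-2,2-dimethylchroman-4-one | CC1(C)CC(=O)c2ccc(O)cc2O1 | starting material
13 | 6-bromo-7-hydroxy-2,2-dimethylchroman-4-one | CC1(C)CC(=O)c2cc(Br)c(O)cc2O1 | intermediate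
14 | 6-bromo-2,2-dimethyl-7-(triisopropylsilyloxy)chroman-4-one | CC1(C)CC(=O)c2cc(Br)c(O[Si](C(C)C)(C(C)C)C(C)C)cc2O1 | intermediate
15 | 6-bromo-2,2-dimethyl-7-(triisopropylsilyloxy)chroman-4-ol (racemic) | CC1(C)CC(O)c2cc(Br)c(O[Si](C(C)C)(C(C)C)C(C)C)cc2O1 | intermediate
16 | 6-bromo-2,2-dimethyl-7-(triisopropylsilyloxy)-2H-chromene | CC1(C)C=Cc2cc(Br)c(O[Si](C(C)C)(C(C)C)C(C)C)cc2O1 | intermediate
17 | 6-[3-(tert-butyldimethylsilyloxy)-3-methylbutyl]-2-[2,2-dimethyl-7-(triisopropylsilyloxy)-2H-chromen-6-yl]-5,7-bis(triisopropylsilyloxy)-2,3-dihydro-1H-inden-1-one (racemic) | CC(C)(O[Si](C)(C)C(C)(C)C)CCc1c(O[Si](C(C)C)(C(C)C)C(C)C)cc2CC(c3cc4c(cc3O[Si](C(C)C)(C(C)C)C(C)C)OC(C)(C)C=C4)C(=O)c2c1O[Si](C(C)C)(C(C)C)C(C)C | intermediate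
18 | 2-(phenylselanyl) derivative of 17 (racemic, in-flask species) | CC(C)(O[Si](C)(C)C(C)(C)C)CCc1c(O[Si](C(C)C)(C(C)C)C(C)C)cc2CC([Se]c5ccccc5)(c3cc4c(cc3O[Si](C(C)C)(C(C)C)C(C)C)OC(C)(C)C=C4)C(=O)c2c1O[Si](C(C)C)(C(C)C)C(C)C | intermediate
19 | 6-[3-(tert-butyldimethylsilyloxy)-3-methylbutyl]-2-[2,2-dimethyl-7-(triisopropylsilyloxy)-2H-chromen-6-yl]-5,7-bis(triisopropylsilyloxy)-1H-inden-1-one | CC(C)(O[Si](C)(C)C(C)(C)C)CCc1c(O[Si](C(C)C)(C(C)C)C(C)C)cc2C=C(c3cc4c(cc3O[Si](C(C)C)(C(C)C)C(C)C)OC(C)(C)C=C4)C(=O)c2c1O[Si](C(C)C)(C(C)C)C(C)C | intermediate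
20 | 3-hydroperoxy-2,3-dihydro derivative of 19 (diastereomer mixture, racemic, in-flask species) | CC(C)(O[Si](C)(C)C(C)(C)C)CCc1c(O[Si](C(C)C)(C(C)C)C(C)C)cc2C(OO)C(c3cc4c(cc3O[Si](C(C)C)(C(C)C)C(C)C)OC(C)(C)C=C4)C(=O)c2c1O[Si](C(C)C)(C(C)C)C(C)C | intermediate
21 | 6-[3-(tert-butyldimethylsilyloxy)-3-methylbutyl]-3-[2,2-dimethyl-7-(triisopropylsilyloxy)-2H-chromen-6-yl]-5,7-bis(triisopropylsilyloxy)-4H-chromen-4-one | CC(C)(O[Si](C)(C)C(C)(C)C)CCc1c(O[Si](C(C)C)(C(C)C)C(C)C)cc2occ(-c3cc4c(cc3O[Si](C(C)C)(C(C)C)C(C)C)OC(C)(C)C=C4)c(=O)c2c1O[Si](C(C)C)(C(C)C)C(C)C | intermediate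
22 | 5,7-dihydroxy-3-(7-hydroxy-2,2-dimethyl-2H-chromen-6-yl)-6-(3-hydroxy-3-methylbutyl)-4H-chromen-4-one | CC(C)(O)CCc1c(O)cc2occ(-c3cc4c(cc3O)OC(C)(C)C=C4)c(=O)c2c1O | target

**Step count and risks**

Total steps: 14. Longest linear sequence: 9 steps (1, 2, 3, 4, 6, 11, 12, 13, 14).

Steps most likely to fail:

1. Step 13 (the step carrying the new-method label).
   - What may go wrong: the arene carbon that must migrate has an ortho acyl group and only meta oxygen donors, so the 1,2-shift may be slower than reversal of the peroxide addition or than hydride shift/dehydration of the hydroperoxide to the 1,3-dione. Peroxide may also add to the carbonyl carbon and start a Baeyer–Villiger-type expansion to a coumarin. The acid may ionise the tertiary silyl ether or add water or peroxide across the chromene double bond.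
   - Fallback (known chemistry only): it sets out from borane 10 and bromide 16 and rejoins the route at 21; the ring oxygen is then brought in as a phenol. Commercial 2-bromoresorcinol is silylated (TIPSOTf, 2,6-lutidine) to 2-bromo-1,3-bis(triisopropylsilyloxy)benzene F1, which is coupled with 10 under the conditions of step 6 to give tert-butyl{[4-(2,6-bis(triisopropylsilyloxy)phenyl)-2-methylbutan-2-yl]oxy}dimethylsilane F2. Sterically governed iridium-catalysed C–H borylation ([Ir(OMe)(cod)]2, dtbpy, B2pin2) at the only C–H without an ortho substituent should give the aryl pinacol boronate F3, and oxidation (NaBO3, THF/H2O) the phenol 4-[3-(tert-butyldimethylsilyloxy)-3-methylbutyl]-3,5-bis(triisopropylsilyloxy)phenol F4, whose two positions ortho to the free hydroxyl are equivalent. Mono-iodination (NIS, CH2Cl2, −20 °C) gives the 2-iodophenol F5. Stille coupling with tributyl(1-ethoxyvinyl)stannane gives the 1-ethoxyvinyl arene F6, which is hydrolysed (dilute HCl, THF, 0 °C) to the o-hydroxyacetophenone F7. DMF dimethyl acetal converts this into the enaminone F8, and iodine-induced cyclisation gives the 3-iodochromone F9. In parallel, Miyaura borylation of 16 (B2pin2, PdCl2(dppf), KOAc) gives the chromenyl pinacol boronate F10, and Suzuki–Miyaura coupling of F9 with F10 (PdCl2(dppf), aq. Na2CO3, DME) gives 21.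

2. Step 11.
   - What may go wrong: slow oxidative addition or reductive elimination with the electron-rich ortho-silyloxy bromide, base-induced loss of aryl silyl groups at 70 °C, or aldol self-condensation of the indanone.
   - Fallback: it sets out from 11 and 16 and rejoins at 19, bypassing 17 and step 12, by making the aryl bond at the enone stage. IBX dehydrogenation of 11 (DMSO, 70 °C) gives the indenone 6-[3-(tert-butyldimethylsilyloxy)-3-methylbutyl]-5,7-bis(triisopropylsilyloxy)-1H-inden-1-one F11. Iodine/pyridine α-iodination of the enone gives the 2-iodoindenone F12. Suzuki–Miyaura coupling of F12 with the chromenyl pinacol boronate F10 (made from 16 as described above) gives 19.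

3. Step 6.
   - What may go wrong: sluggish oxidative addition or transmetalation at a bromide flanked by two OTIPS groups, leading to protodebromination or β-hydride elimination of the alkyl-palladium species.
   - Fallback: it sets out from 7 and rejoins at 11, replacing the sp3 coupling by a sterically undemanding sp coupling. Sonogashira coupling of 7 with commercial 2-methylbut-3-yn-2-ol (PdCl2(PPh3)2, CuI, Et3N/THF, 65 °C) gives the aryl alkynol 6-(3-hydroxy-3-methylbut-1-yn-1-yl)-5,7-bis(triisopropylsilyloxy)-2,3-dihydro-1H-inden-1-one F13. Hydrogenation (H2, Pd/C, EtOAc; no chromene is present yet) gives the saturated tertiary alcohol 6-(3-hydroxy-3-methylbutyl)-5,7-bis(triisopropylsilyloxy)-2,3-dihydro-1H-inden-1-one F14. Silylation (TBSOTf, 2,6-lutidine) gives 11.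

**Further compounds**

F1 | step 13 | 2-bromo-1,3-bis(triisopropylsilyloxy)benzene | CC(C)[Si](Oc1cccc(O[Si](C(C)C)(C(C)C)C(C)C)c1Br)(C(C)C)C(C)C
F2 | step 13 | tert-butyl{[4-(2,6-bis(triisopropylsilyloxy)phenyl)-2-methylbutan-2-yl]oxy}dimethylsilane | CC(C)(O[Si](C)(C)C(C)(C)C)CCc1c(O[Si](C(C)C)(C(C)C)C(C)C)cccc1O[Si](C(C)C)(C(C)C)C(C)C
F3 | step 13 | 2-{4-[3-(tert-butyldimethylsilyloxy)-3-methylbutyl]-3,5-bis(triisopropylsilyloxy)phenyl}-4,4,5,5-tetramethyl-1,3,2-dioxaborolane | CC(C)(O[Si](C)(C)C(C)(C)C)CCc1c(O[Si](C(C)C)(C(C)C)C(C)C)cc(B2OC(C)(C)C(C)(C)O2)cc1O[Si](C(C)C)(C(C)C)C(C)C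
F4 | step 13 | 4-[3-(tert-butyldimethylsilyloxy)-3-methylbutyl]-3,5-bis(triisopropylsilyloxy)phenol | CC(C)(O[Si](C)(C)C(C)(C)C)CCc1c(O[Si](C(C)C)(C(C)C)C(C)C)cc(O)cc1O[Si](C(C)C)(C(C)C)C(C)C
F5 | step 13 | 4-[3-(tert-butyldimethylsilyloxy)-3-methylbutyl]-2-iodo-3,5-bis(triisopropylsilyloxy)phenol | CC(C)(O[Si](C)(C)C(C)(C)C)CCc1c(O[Si](C(C)C)(C(C)C)C(C)C)cc(O)c(I)c1O[Si](C(C)C)(C(C)C)C(C)C
F6 | step 13 | 4-[3-(tert-butyldimethylsilyloxy)-3-methylbutyl]-2-(1-ethoxyvinyl)-3,5-bis(triisopropylsilyloxy)phenol | CCOC(=C)c1c(O)cc(O[Si](C(C)C)(C(C)C)C(C)C)c(CCC(C)(C)O[Si](C)(C)C(C)(C)C)c1O[Si](C(C)C)(C(C)C)C(C)C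
F7 | step 13 | 1-{3-[3-(tert-butyldimethylsilyloxy)-3-methylbutyl]-6-hydroxy-2,4-bis(triisopropylsilyloxy)phenyl}ethan-1-one | CC(=O)c1c(O)cc(O[Si](C(C)C)(C(C)C)C(C)C)c(CCC(C)(C)O[Si](C)(C)C(C)(C)C)c1O[Si](C(C)C)(C(C)C)C(C)C
F8 | step 13 | (E)-1-{3-[3-(tert-butyldimethylsilyloxy)-3-methylbutyl]-6-hydroxy-2,4-bis(triisopropylsilyloxy)phenyl}-3-(dimethylamino)prop-2-en-1-one | CN(C)/C=C/C(=O)c1c(O)cc(O[Si](C(C)C)(C(C)C)C(C)C)c(CCC(C)(C)O[Si](C)(C)C(C)(C)C)c1O[Si](C(C)C)(C(C)C)C(C)C
F9 | step 13 | 6-[3-(tert-butyldimethylsilyloxy)-3-methylbutyl]-3-iodo-5,7-bis(triisopropylsilyloxy)-4H-chromen-4-one | CC(C)(O[Si](C)(C)C(C)(C)C)CCc1c(O[Si](C(C)C)(C(C)C)C(C)C)cc2occ(I)c(=O)c2c1O[Si](C(C)C)(C(C)C)C(C)C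
F10 | step 13 | 2-[2,2-dimethyl-7-(triisopropylsilyloxy)-2H-chromen-6-yl]-4,4,5,5-tetramethyl-1,3,2-dioxaborolane | CC1(C)C=Cc2cc(B3OC(C)(C)C(C)(C)O3)c(O[Si](C(C)C)(C(C)C)C(C)C)cc2O1
F11 | step 11 | 6-[3-(tert-butyldimethylsilyloxy)-3-methylbutyl]-5,7-bis(triisopropylsilyloxy)-1H-inden-1-one | CC(C)(O[Si](C)(C)C(C)(C)C)CCc1c(O[Si](C(C)C)(C(C)C)C(C)C)cc2C=CC(=O)c2c1O[Si](C(C)C)(C(C)C)C(C)C
F12 | step 11 | 6-[3-(tert-butyldimethylsilyloxy)-3-methylbutyl]-2-iodo-5,7-bis(triisopropylsilyloxy)-1H-inden-1-one | CC(C)(O[Si](C)(C)C(C)(C)C)CCc1c(O[Si](C(C)C)(C(C)C)C(C)C)cc2C=C(I)C(=O)c2c1O[Si](C(C)C)(C(C)C)C(C)C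
F13 | step 6 | 6-(3-hydroxy-3-methylbut-1-yn-1-yl)-5,7-bis(triisopropylsilyloxy)-2,3-dihydro-1H-inden-1-one | CC(C)(O)C#Cc1c(O[Si](C(C)C)(C(C)C)C(C)C)cc2CCC(=O)c2c1O[Si](C(C)C)(C(C)C)C(C)C
F14 | step 6 | 6-(3-hydroxy-3-methylbutyl)-5,7-bis(triisopropylsilyloxy)-2,3-dihydro-1H-inden-1-one | CC(C)(O)CCc1c(O[Si](C(C)C)(C(C)C)C(C)C)cc2CCC(=O)c2c1O[Si](C(C)C)(C(C)C)C(C)C
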